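Target does not keep.

common to all: initiator 0.77 mM

|  | substrate | coupling partner | time | remark |
|---|---|---|---|---|
| south | 0.055 M | 0.0522 M | 40 s | a closed flask charged with all of it at once and left for 40 s |
| south-east | 0.055 M (fed, over 32.0 s) | 0.0522 M | 40 s | all but substrate at the start; substrate goes in evenly over 32.0 s, the run ends at 40 s |
| north-west | 0.055 M | 0.0522 M |  | a single well-mixed tank run continuously and read at steady state, 40 s in it on average |
| east | 0.055 M | 0.0522 M (fed, over 32.0 s) | 40 s | a stirred flask in which coupling partner is dosed at a steady rate over 32.0 s without added volume, worked up at 40 s |

* the set-up with the highest share of target in all that became target or over-reaction product, at the outlet or at the end ("none" if the first two lie within 2 percentage points) (south / south-east / north-west / east / none)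
* share of target in all that became target or over-reaction product, at the outlet or at the end, south
* share of target in all that became target or over-reaction product, at the outlet or at the end, south-east
* share of target in all that became target or over-reaction product, at the outlet or at the end, north-west
* share of target in all that became target or over-reaction product, at the outlet or at the end, east

- percent here means substrate units held: one self-condensation product counts as two
- a doubled species enters its step squared and goes two at a time
- the stated concentrations are those of everything mixed, before any reaction; amounts are the same in each set-up
- the feed brings no volume worth counting
- run time (south): 40 s

    initiator → 2 initiating radical (k1 = 0.082 s⁻¹)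
    substrate + initiating radical → capped initiator + first chain carrier (k2 = 93000 M⁻¹ s⁻¹)
    coupling partner + first chain carrier → target + second chain carrier (k3 = 4100 M⁻¹ s⁻¹)
    substrate + second chain carrier → released group + first chain carrier (k4 = 4600 M⁻¹ s⁻¹)
    first chain carrier → ended carrier (k5 = 11 s⁻¹)
    2 second chain carrier → ended chains (k6 = 2 × 10⁶ M⁻¹ s⁻¹)
    2 substrate → self-condensation product (k7 = 1.2 M⁻¹ s⁻¹)
    coupling partner + target → over-reaction product (k8 = 1.0 M⁻¹ s⁻¹)

Once made, target is eaten by coupling partner in step 8, a pseudo-first-order loss while the partner stays near its charge. South gives 2.09 for the exposure, the constant of step 8 times the coupling partner times the time target spends beside it. The fraction of a target that survives is the exponential of minus its exposure. Its half-life of 13 s is shorter than the 40 s run, so the share must fall well short of complete.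

I solve south at both ends. Target made at the first instant gives a share of 12.4%, and target made evenly to the end gives 42.0%. Making is front-loaded, because step 7 alone halves the substrate in 7.58 s and step 1 alone halves the initiator in 8.45 s, both well inside the run. But late target survives best, so the tail counts for more than its amount. I join the ends at their midpoint, 27.2%. Coupling partner also falls during the run, so this exposure is too high and my figure is probably low.

South-east has the same partner, but its substrate arrives over 32.0 s; target made evenly over that time gives 32.0%. In the north-west tank the share is one over one plus the exposure. East lowers the exposure itself, to 1.25 for target made at the start. One objection is that thin partner lets the first chain carrier die by step 5. Yet step 3 overtakes step 5 once the partner reaches 2.68 mM, which the feed supplies in 1.64 s if none is used. That costs target, but the share compares target with its own over-reaction product. I carry the midpoint to east, though its upper end assumes a steady partner.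

| Set-up | Exposure from the start | My share |
|---|---|---|
| south | 2.09 | 27.2% |
| south-east | 2.09 | 32.0% |
| north-west | 2.09 | 32.4% |
| east | 1.25 | 42.9% |

The forecast chooses east, with 33% for south, 40% for south-east, 38% for north-west and 44% for east, and reasons that “Dosing coupling partner keeps that loss smallest during the early period when target is made”. I also choose east, but its south figure stands above mine.

The simulation gives east as best, with 31.9% for south, 38.9% for south-east, 38.3% for north-west and 43.5% for east.

In south, target has a half-life of 14 s at 4.46 s against the 40 s run, and at 40.0 s it is made at 0.261 of the rate at which it is used up. With 70% of the coupling partner left, the mean of start and end puts south's exposure at 1.77, and the ends become 17.0% and 46.9%, with 31.9% between them.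

For the neighbour of south charged with 0.013 M of coupling partner, the exposure is 0.520, so the ends are 59.5% and 77.9%, with a midpoint of 68.7%. The computed share in that flask is 77.6%.

The numbers belong to no real substance; the result is computed.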